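**Plan**

1. Retrosynthetic cuts: first the C11–O aryl ether, then C5–C10 and C8–C9 together (retro-[4+2]), then C6–C7 (alkenyl–allenyl coupling) and C3–C4 (propargylation of an aldehyde obtained from methyl geranate).
2. Enabling feature: ring B is a 3-methylidenecyclohexene (C6=C7 beside the exocyclic C8=C12). This is the retron of a Diels–Alder reaction between a vinylallene (C5=C6–C7=C8=C12) and the C9=C10 alkene, with the four ring A carbons C1–C4 as the tether.
3. Forward: C11–C9–C10–C1–C2–C3 comes from methyl geranate, C4–C6 with both methyls from 3-bromo-3-methylbut-1-yne, and C7/C8/C12 from a propargyl carbonate. Rings A and B then close together in one step from an acyclic, achiral keto enal, and the coumarin is attached last.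
4. Helpers: C11 as aldehyde (iminium activation of the dienophile) and C3 as ketone (no stereocentre before the cyclisation). One hydride reduction removes both; no protecting group is used.
5. Stereochemistry: C9/C10 from the (E)-enal geometry, C5 from the endo transition state (trans fusion), absolute configuration from a chiral imidazolidinone catalyst, and C3 from equatorial hydride delivery to the ring A ketone.

Key step: step 7

Remark: atom labels C1–C12 in the explanations use drimane numbering of the target (ring A = C1–C5, C10; ring B = C5–C10; C11 = OCH2; C12 = exocyclic CH2). Compounds 6, 7, 9 and 10 are racemic at the carbinol carbon that becomes C3, which is oxidised in step 6. Catalyst-bound species of the catalytic cycles (iminium ions, organopalladium complexes) are taken as forms of the catalyst and carry no number.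

**Route**

Step 1
Reactants: 1 methyl (2E)-3,7-dimethylocta-2,6-dienoate (methyl geranate)
Product: 3 methyl (2E)-3-methyl-6-oxohex-2-enoate, via secondary ozonide 2 (not isolated)
Conditions: O3, CH2Cl2, −78 °C, Sudan Red 7B as end-point indicator; then Me2S, −78 °C to rt
Reagents that add atoms: ozone, [O-][O+]=O
Why: Chemoselective ozonolysis with reductive work-up should consume the electron-rich trisubstituted alkene far faster than the ester-conjugated alkene, whose E geometry (the later C9=C10 dienophile geometry) stays untouched.

Step 2
Reactants: 3 methyl (2E)-3-methyl-6-oxohex-2-enoate; 4 3-bromo-3-methylbut-1-yne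
Product: 6 methyl (2E)-6-hydroxy-3,7,7-trimethylnon-2-en-8-ynoate (racemic), via allenylzinc bromide 5 (not isolated)
Conditions: Zn dust, THF, 0 °C to rt; then 1 M HCl
Reagents that add atoms: none
Why: In this Barbier-type propargylation zinc inserts into the tertiary propargylic bromide to give the allenylzinc bromide, which should add to the aldehyde (not the ester) through a cyclic SE2' transition state at its dimethyl-substituted carbon, forming the C3–C4 bond and the quaternary C4; the new carbinol centre is racemic, which is harmless because C3 is a ketone in the key step.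

Step 3
Reactants: 6 methyl (2E)-6-hydroxy-3,7,7-trimethylnon-2-en-8-ynoate
Product: 7 methyl (2E,8E)-6-hydroxy-3,7,7-trimethyl-9-(4,4,5,5-tetramethyl-1,3,2-dioxaborolan-2-yl)nona-2,8-dienoate
Conditions: pinacolborane (2.2 equiv), dicyclohexylborane (10 mol%), THF, rt; aqueous work-up
Reagents that add atoms: pinacolborane, CC1(C)OBOC1(C)C
Why: Dialkylborane-catalysed hydroboration of the terminal alkyne is syn and anti-Markovnikov (boron away from the quaternary C4), so it should give the (E)-alkenylboronate that fixes the E geometry of the later C5=C6 diene bond, while the enoate and the hindered hydroxyl are tolerated.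

Step 4
Reactants: 7 methyl (2E,8E)-6-hydroxy-3,7,7-trimethyl-9-(4,4,5,5-tetramethyl-1,3,2-dioxaborolan-2-yl)nona-2,8-dienoate; 8 methyl prop-2-yn-1-yl carbonate
Product: 9 methyl (2E,8E)-6-hydroxy-3,7,7-trimethyldodeca-2,8,10,11-tetraenoate
Conditions: Pd(PPh3)4 (5 mol%), THF, 40 °C
Reagents that add atoms: none
Why: In this Suzuki–Miyaura-type coupling of an alkenylboronate with a propargylic carbonate, SN2' oxidative addition of zerovalent palladium to 8 with loss of CO2 gives an allenylpalladium methoxide (divalent palladium) that transmetalates without added base, and reductive elimination should join C6 to C7 as the (E)-vinylallene with retention of alkene geometry.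

Step 5
Reactants: 9 methyl (2E,8E)-6-hydroxy-3,7,7-trimethyldodeca-2,8,10,11-tetraenoate
Product: 10 (2E,8E)-3,7,7-trimethyldodeca-2,8,10,11-tetraene-1,6-diol
Conditions: i-Bu2AlH (3.5 equiv), CH2Cl2, −78 °C; then aq. potassium sodium tartrate
Reagents that add atoms: none
Why: Hydride reduction of the conjugated ester with i-Bu2AlH proceeds in the 1,2 sense to the allylic alcohol at −78 °C, where the allene and both alkenes should be inert, and it turns the dienophile into an unactivated alkene so the vinylallene can be handled.

Step 6
Reactants: 10 (2E,8E)-3,7,7-trimethyldodeca-2,8,10,11-tetraene-1,6-diol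
Product: 11 (2E,8E)-3,7,7-trimethyl-6-oxododeca-2,8,10,11-tetraenal
Conditions: Dess–Martin periodinane (2.6 equiv), NaHCO3, CH2Cl2, 0 °C; product kept cold and used at once
Reagents that add atoms: none
Why: Buffered Dess–Martin oxidation should convert the allylic alcohol to the (E)-enal without E/Z isomerisation and the hindered secondary alcohol to the C3 ketone, which removes the racemic centre and gives an achiral cyclisation substrate whose ketone has no α-hydrogen on the C4 side.

Step 7
Reactants: 11 (2E,8E)-3,7,7-trimethyl-6-oxododeca-2,8,10,11-tetraenal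
Product: 12 (1S,4aR,8aS)-5,5,8a-trimethyl-2-methylidene-6-oxo-1,2,4a,5,6,7,8,8a-octahydronaphthalene-1-carbaldehyde
Conditions: (2S,5S)-5-benzyl-2-tert-butyl-3-methylimidazolidin-4-one trifluoroacetate (20 mol%), MeCN/H2O 98:2, −20 to 4 °C
Reagents that add atoms: none
Why: Proposed new method: the secondary amine salt condenses reversibly with the C11 aldehyde to an (E)-iminium ion whose lowered LUMO lets C9=C10 act as dienophile towards the s-cis vinylallene C5=C6–C7=C8(=C12) in a concerted, asynchronous [4+2] cycloaddition (C5–C10 at the iminium β-carbon ahead of C8–C9), and hydrolysis of the product iminium releases 12 and the catalyst; the closest known reaction type is the imidazolidinone-catalysed enantioselective intramolecular Diels–Alder reaction of 2,7,9-trienals, not yet shown for a β,β-disubstituted enal that forms a quaternary carbon or for a vinylallene diene, although iminium-catalysed conjugate additions to β,β-disubstituted enals and thermal or Lewis-acid vinylallene Diels–Alder reactions are known. Ring A (C1–C5, C10) is the tether ring, closed by the C5–C10 bond alone in an exo mode with respect to both the dienophile and the diene, and ring B (C5–C10) is the new cyclohexene, closed by C5–C10 and C8–C9 together, the allene leaving C8=C12 as the exocyclic methylidene next to C6=C7. C9 and C10 are set relative to each other by suprafacial addition to the (E)-enal (C11 cis to the C10 methyl), C5 relative to C10 by the endo transition state (iminium carbon C11 and the C10 methyl under the diene, tether C1–C4 as a chair on the outside), which gives the trans ring fusion, and the absolute sense by the catalyst, whose benzyl and tert-butyl groups should cover the Re face of C9 so that C8 adds to its Si face, which corresponds to 5R,9S,10S. The step needs endo over exo selectivity, one π-face, retention of the enal geometry and a catalysed rate above the uncatalysed one; the (E)-diene with C4 on the outside, the unhindered sp-hybridised C8 terminus, the strain released from the allene and the gem-dimethyl group at C4 should give reactivity at low temperature, and the C3 ketone keeps 11 achiral so that the catalyst alone decides the configuration.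

Step 8
Reactants: 12 (1S,4aR,8aS)-5,5,8a-trimethyl-2-methylidene-6-oxo-1,2,4a,5,6,7,8,8a-octahydronaphthalene-1-carbaldehyde
Product: 13 (2R,4aS,5S,8aR)-5-(hydroxymethyl)-1,1,4a-trimethyl-6-methylidene-1,2,3,4,4a,5,6,8a-octahydronaphthalen-2-ol
Conditions: LiBH(s-Bu)3 (L-Selectride, 2.5 equiv), THF, −78 °C, on the crude adduct; then H2O
Reagents that add atoms: none
Why: In this bulky-hydride carbonyl reduction the aldehyde should be reduced first (before C9 can epimerise or move into conjugation) and the C3 ketone by equatorial attack, because the axial approach on the α-face is screened by the axial hydrogens at C1 and C5; the hydroxyl therefore ends up axial (3α, 3R), as is usual for 4,4-dimethyl-3-oxo terpenoids.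

Step 9
Reactants: 13 (2R,4aS,5S,8aR)-5-(hydroxymethyl)-1,1,4a-trimethyl-6-methylidene-1,2,3,4,4a,5,6,8a-octahydronaphthalen-2-ol; 14 7-hydroxy-2H-chromen-2-one (umbelliferone)
Product: 15 7-{[(1S,4aR,6R,8aS)-6-hydroxy-5,5,8a-trimethyl-2-methylidene-1,2,4a,5,6,7,8,8a-octahydronaphthalen-1-yl]methoxy}-2H-chromen-2-one (target)
Conditions: PPh3, diisopropyl azodicarboxylate, THF, 0 °C to rt
Reagents that add atoms: none
Why: In this Mitsunobu etherification the acidic phenol (pKa about 8) should displace the alkoxyphosphonium group of the primary C11 alcohol, while the axial C3 hydroxyl flanked by the gem-dimethyl group is too hindered to be activated, and no stereocentre is touched.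

**Compound list**

1 | methyl (2E)-3,7-dimethylocta-2,6-dienoate | COC(=O)/C=C(\C)CCC=C(C)C | starting material
2 | methyl (2E)-5-(5,5-dimethyl-1,2,4-trioxolan-3-yl)-3-methylpent-2-enoate | COC(=O)/C=C(\C)CCC1OOC(C)(C)O1 | intermediate (not isolated)
3 | methyl (2E)-3-methyl-6-oxohex-2-enoate | COC(=O)/C=C(\C)CCC=O | intermediate
4 | 3-bromo-3-methylbut-1-yne | CC(C)(Br)C#C | starting material
5 | bromo(3-methylbuta-1,2-dien-1-yl)zinc | CC(C)=C=C[Zn]Br | intermediate (not isolated)
6 | methyl (2E)-6-hydroxy-3,7,7-trimethylnon-2-en-8-ynoate (racemic) | COC(=O)/C=C(\C)CCC(O)C(C)(C)C#C | intermediate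
7 | methyl (2E,8E)-6-hydroxy-3,7,7-trimethyl-9-(4,4,5,5-tetramethyl-1,3,2-dioxaborolan-2-yl)nona-2,8-dienoate (racemic) | COC(=O)/C=C(\C)CCC(O)C(C)(C)/C=C/B1OC(C)(C)C(C)(C)O1 | intermediate
8 | methyl prop-2-yn-1-yl carbonate | COC(=O)OCC#C | starting material
9 | methyl (2E,8E)-6-hydroxy-3,7,7-trimethyldodeca-2,8,10,11-tetraenoate (racemic) | COC(=O)/C=C(\C)CCC(O)C(C)(C)/C=C/C=C=C | intermediate
10 | (2E,8E)-3,7,7-trimethyldodeca-2,8,10,11-tetraene-1,6-diol (racemic) | OC/C=C(\C)CCC(O)C(C)(C)/C=C/C=C=C | intermediate
11 | (2E,8E)-3,7,7-trimethyl-6-oxododeca-2,8,10,11-tetraenal | O=C/C=C(\C)CCC(=O)C(C)(C)/C=C/C=C=C | intermediate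
12 | (1S,4aR,8aS)-5,5,8a-trimethyl-2-methylidene-6-oxo-1,2,4a,5,6,7,8,8a-octahydronaphthalene-1-carbaldehyde | C=C1C=C[C@H]2C(C)(C)C(=O)CC[C@]2(C)[C@H]1C=O | intermediate
13 | (2R,4aS,5S,8aR)-5-(hydroxymethyl)-1,1,4a-trimethyl-6-methylidene-1,2,3,4,4a,5,6,8a-octahydronaphthalen-2-ol | C=C1C=C[C@H]2C(C)(C)[C@H](O)CC[C@]2(C)[C@H]1CO | intermediate
14 | 7-hydroxy-2H-chromen-2-one | Oc1ccc2ccc(=O)oc2c1 | starting material
15 | 7-{[(1S,4aR,6R,8aS)-6-hydroxy-5,5,8a-trimethyl-2-methylidene-1,2,4a,5,6,7,8,8a-octahydronaphthalen-1-yl]methoxy}-2H-chromen-2-one | C=C1C=C[C@H]2C(C)(C)[C@H](O)CC[C@]2(C)[C@H]1COc1ccc2ccc(=O)oc2c1 | target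

**Step count and risks**

Total step count: 9. Longest linear sequence: 9 steps (1 to 15).

Steps most likely to fail:

1. Step 7 (Proposed new method). Iminium formation and cycloaddition at the fully substituted β-carbon may be slow, so that the uncatalysed cyclisation (racemic and less endo-selective) competes. Reversible dienamine formation may scramble the enal geometry and with it the C9 configuration. Facial discrimination may be lower than for β-monosubstituted enals. Fallback with known chemistry, from 11 back to 13: cyclisation of 11 with Me2AlCl (CH2Cl2, −78 to −20 °C; Lewis-acid-promoted intramolecular Diels–Alder reaction of a trienal) should give the racemic trans-fused adduct, that is 12 together with its enantiomer (1R,4aS,8aR)-5,5,8a-trimethyl-2-methylidene-6-oxo-1,2,4a,5,6,7,8,8a-octahydronaphthalene-1-carbaldehyde F1. Reduction as in step 8 gives 13 together with its enantiomer (2S,4aR,5R,8aS)-5-(hydroxymethyl)-1,1,4a-trimethyl-6-methylidene-1,2,3,4,4a,5,6,8a-octahydronaphthalen-2-ol F2. Esterification of the primary hydroxyl with (S)-2-methoxy-2-phenylacetic acid (dicyclohexylcarbodiimide, 4-dimethylaminopyridine) gives the diastereomeric esters [(1S,4aR,6R,8aS)-6-hydroxy-5,5,8a-trimethyl-2-methylidene-1,2,4a,5,6,7,8,8a-octahydronaphthalen-1-yl]methyl (2S)-2-methoxy-2-phenylacetate F3 and [(1R,4aS,6S,8aR)-6-hydroxy-5,5,8a-trimethyl-2-methylidene-1,2,4a,5,6,7,8,8a-octahydronaphthalen-1-yl]methyl (2S)-2-methoxy-2-phenylacetate F4, which are separated by chromatography. Methanolysis of F3 (K2CO3, MeOH) returns 13.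

2. Step 4. The vinylallene ester may cyclise thermally at the coupling temperature, coupling may occur at the propargylic instead of the allenic terminus, or the boronate may protodeboronate. Fallback, from 7 back to 9: ipso-iododeboronation with retention (N-iodosuccinimide, MeCN) gives methyl (2E,8E)-6-hydroxy-9-iodo-3,7,7-trimethylnona-2,8-dienoate F5. Stille coupling of F5 with tributyl(propa-1,2-dien-1-yl)stannane (Pd(PPh3)4, CuI, DMF, rt) reverses the polarity of the C6–C7 bond formation and should give 9 at room temperature.

3. Step 9. Displacement at the β-branched, neopentyl-like C11 alkoxyphosphonium centre may be slow, so that elimination or alkylation of the reduced azodicarboxylate takes over. Fallback, from 13 back to 15: palladium-catalysed C–O cross-coupling of the primary alcohol of 13 with commercial 7-bromo-2H-chromen-2-one in place of 14 (Pd(OAc)2, t-BuBrettPhos, Cs2CO3, toluene, 80 °C) forms the aryl–oxygen bond instead of the C11–oxygen bond and avoids substitution at C11. This fallback makes no compound outside the list (F0).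

**Further compounds**

F1 | step 7 | (1R,4aS,8aR)-5,5,8a-trimethyl-2-methylidene-6-oxo-1,2,4a,5,6,7,8,8a-octahydronaphthalene-1-carbaldehyde | C=C1C=C[C@@H]2C(C)(C)C(=O)CC[C@@]2(C)[C@@H]1C=O
F2 | step 7 | (2S,4aR,5R,8aS)-5-(hydroxymethyl)-1,1,4a-trimethyl-6-methylidene-1,2,3,4,4a,5,6,8a-octahydronaphthalen-2-ol | C=C1C=C[C@@H]2C(C)(C)[C@@H](O)CC[C@@]2(C)[C@@H]1CO
F3 | step 7 | [(1S,4aR,6R,8aS)-6-hydroxy-5,5,8a-trimethyl-2-methylidene-1,2,4a,5,6,7,8,8a-octahydronaphthalen-1-yl]methyl (2S)-2-methoxy-2-phenylacetate | C=C1C=C[C@H]2C(C)(C)[C@H](O)CC[C@]2(C)[C@H]1COC(=O)[C@@H](OC)c1ccccc1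
F4 | step 7 | [(1R,4aS,6S,8aR)-6-hydroxy-5,5,8a-trimethyl-2-methylidene-1,2,4a,5,6,7,8,8a-octahydronaphthalen-1-yl]methyl (2S)-2-methoxy-2-phenylacetate | C=C1C=C[C@@H]2C(C)(C)[C@@H](O)CC[C@@]2(C)[C@@H]1COC(=O)[C@@H](OC)c1ccccc1
F5 | step 4 | methyl (2E,8E)-6-hydroxy-9-iodo-3,7,7-trimethylnona-2,8-dienoate | COC(=O)/C=C(\C)CCC(O)C(C)(C)/C=C/I
F0 | step 9 | none | none
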